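**Late gains.** At late times Friday's readings add about 6.86 parts of other capture product per part of target between 2.00 h and 2.50 h, a gain read from small differences, and the new flask has to be judged against it.

| flask | starting material | first nucleophile | second nucleophile | remark | time |
|---|---|---|---|---|---|
| Saturday's | 0.054 M | 1 equiv | 1.2 equiv | run made earlier |  |
| Friday's | 0.12 M | 1 equiv | 1.2 equiv | run made earlier |  |
| Thursday's | 0.081 M | 1 equiv | 0.60 equiv | run made earlier |  |
| flask | 0.081 M | 1.00 equiv | 1.20 equiv |  | 2.5 h |

- Saturday's (time / h: other capture product / %, target / %): 0.200: 5.4, 13.1; 0.500: 13.4, 25.9; 1.00: 25.6, 37.4; 2.50: 47.8, 44.3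
- Friday's (time / h: other capture product / %, target / %): 0.667: 17.2, 31.3; 1.33: 32.7, 41.2; 2.00: 42.8, 44.0; 2.50: 47.6, 44.7
- Thursday's (time / h: other capture product / %, target / %): 0.333: 5.0, 22.9; 0.833: 14.6, 42.4; 1.50: 25.9, 51.3; 2.50: 37.8, 54.0

(standard deviation of a reading: 0.3 percentage points)

- the analysis behind the earlier runs scatters by 0.3 percentage points, standard deviation

1. share of other capture product in other capture product plus target at 80 s
2. share of other capture product in other capture product plus target at 12 min
3. share of other capture product in other capture product plus target at 2.5 h

**One number.** Saturday's run has the flask's charge ratio, and its ratio of other capture product to target moves from 0.412 at 0.200 h to 0.517 at 0.500 h. Carried back at that pace to 80 s, it gives 0.360. This split, the parts of other capture product formed per part of target at that early time, is a selectivity factor multiplied by the charge ratio, and it gives a share of 26.5 %.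

**Its test.** If c(first nucleophile) and c(second nucleophile) fell only by the products counted, Friday's split would reach 0.393 at 2.50 h, far below the late gain, so one number is not enough. The late shares are therefore read instead: 51.9 % on Saturday and 51.6 % on Friday, and the flask's concentration lies between theirs.

**The forecast.** It gives 27 %, 29.3 % and 51.8 %, holding that “The first nucleophile must also be lost first-order”; its early share stands above the one reckoned here.

**The flask.** The flask gives 27.5 %, 30.0 % and 51.6 %, so the forecast stands; late shares parting with concentration in a run would have overturned its late figure. The flask's ratio at 80 s is 0.379, against the split of 0.360.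

    starting material → intermediate (k = 2.80 × 10⁻⁴ /s)
    first nucleophile + intermediate → target (k = 4.50 /M/s)
    second nucleophile + intermediate → other capture product (k = 1.40 /M/s)
    first nucleophile → decomposed reagent (k = 2.50 × 10⁻⁴ /s)

By its decomposition path alone, the first nucleophile has a half-life of 0.77 h, close to the 0.69 h of the starting material by its path to the intermediate alone. At 0.611 h in the flask, decomposition uses the first nucleophile 1.1 times as fast as capture into target does. With 0.250 equiv of first nucleophile, the split scales to 1.44, a share of 59.0 % at 80 s, and that neighbouring flask gives 60.4 % at that time.

All runs stem from a simulated flask with constants of no real substance; noise was put on by code.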